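**Retrosynthetic overview**

1. The route rests on ring carbon C8, which is sp2, carries C19 and has C9 cis to C6 across C7=C8, and on its sp3 neighbour C9. A (Z)-iodoalkene stores that geometry and the terminal CH2 of a (Z)-1,3-diene supplies C9, so the 14-membered carbocycle is closed last at C8–C9 by B-alkyl Suzuki–Miyaura coupling.
2. The seco iodo-diene is cut at C3–C4 (Evans syn-aldol, sets C3 and C4) and at C15–O (acid-mediated cycloetherification of the C3/C15 diol, closes the THF ring).
3. The aldehyde half (C9–C15 and C1–C3) comes from neryl acetate: Shi epoxidation of the distal alkene and SN2 opening by a vinylcopper reagent set C1, and the Z C11=C12 alkene is that of nerol.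
4. The imide half (C4–C8, C18, C19) comes from hex-5-enoyl chloride by cross-metathesis to the enal and α-iodination.
5. Ring order: THF ring (step 14), then the 14-membered ring (step 19); the malonate and the enal are installed after ring closure.

Key step: step 19

Assumption: cembrane numbering is used (C1 bears C15, C3 the ether oxygen, C4 the CH2O carbon C18, C8 the formyl carbon C19, C12 the methyl C20), and C19 is carried as a TBDPS ether (more acid-stable than TBS) so that it survives the acid of step 14.

**Route**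

Step 1
Reactants: 1 neryl acetate
Product: 2 (2Z)-5-[(2R)-3,3-dimethyloxiran-2-yl]-3-methylpent-2-en-1-yl acetate
Conditions: Shi ketone from D-fructose (30 mol%), Oxone (2KHSO5·KHSO4·K2SO4), K2CO3, Bu4NHSO4, MeCN/CH2(OMe)2/aq. Na2B4O7 buffer, 0 °C
Reagents that add atoms: potassium peroxymonosulfate KHSO5 (active part of Oxone), [K+].[O-]S(=O)(=O)OO
Why: Shi asymmetric epoxidation, in which the chiral dioxirane attacks the electron-rich distal C1=C15 alkene rather than the alkene deactivated by the allylic acetate, and the spiro transition state of the D-fructose ketone should deliver oxygen to the face that makes C1 (R).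

Step 2
Reactants: 2 epoxy acetate
Product: 3 (2Z)-5-[(2R)-3,3-dimethyloxiran-2-yl]-3-methylpent-2-en-1-ol
Conditions: K2CO3 (0.2 equiv), MeOH, 0 °C → rt
Reagents that add atoms: none
Why: Base-catalysed methanolysis removes the allylic acetate, which would act as a leaving group under copper catalysis in step 3, while the trisubstituted epoxide is inert to carbonate in methanol.

Step 3
Reactants: 3 epoxy alcohol
Product: 4 (2Z,6R)-6-(2-hydroxypropan-2-yl)-3-methylocta-2,7-dien-1-ol
Conditions: CH2=CHMgBr (4 equiv), CuI (20 mol%), THF, −30 → 0 °C; aq. NH4Cl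
Reagents that add atoms: vinylmagnesium bromide, C=C[Mg]Br
Why: Copper-catalysed SN2 opening of the epoxide by the vinyl Grignard reagent at the secondary carbon C1 (the tertiary C15 is blocked) with inversion, so that the (R)-epoxide gives (R)-C1 bearing the vinyl group that becomes C2–C3; the first equivalent only deprotonates the C10 hydroxyl.

Step 4
Reactants: 4 diol
Product: 5 (2Z,6R)-6-(2-hydroxypropan-2-yl)-3-methylocta-2,7-dien-1-yl acetate
Conditions: Ac2O (1.1 equiv), pyridine, CH2Cl2, 0 °C
Reagents that add atoms: acetic anhydride, CC(=O)OC(C)=O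
Why: Selective acylation of the primary allylic hydroxyl over the tertiary C15 carbinol; acetate is chosen because LiBH4 removes it in step 15 together with the auxiliary.

Step 5
Reactants: 5 hydroxy acetate
Product: 6 (2Z,6R)-3-methyl-6-[2-(triethylsilyloxy)propan-2-yl]octa-2,7-dien-1-yl acetate
Conditions: TESOTf, 2,6-lutidine, CH2Cl2, −78 → 0 °C
Reagents that add atoms: triethylsilyl triflate, CC[Si](CC)(CC)OS(=O)(=O)C(F)(F)F
Why: Silylation of the hindered tertiary alcohol with a silyl triflate, which prevents lactol formation once C3 is an aldehyde.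

Step 6
Reactants: 6 TES ether
Product: 8 (2Z,6R)-8-hydroxy-3-methyl-6-[2-(triethylsilyloxy)propan-2-yl]oct-2-en-1-yl acetate, via B-alkyl-9-BBN 7 (not isolated)
Conditions: 9-BBN (1.5 equiv), THF, 0 °C → rt; then NaBO3·4H2O, H2O, rt
Reagents that add atoms: 9-BBN (boron in 7), [H]B1C2CCCC1CCC2; sodium perborate (oxygen in 8), [Na+].[O-]OB=O
Why: Hydroboration–oxidation, in which the bulky borane adds anti-Markovnikov to the monosubstituted vinyl group only and leaves the trisubstituted C11=C12 alkene, and perborate oxidises the C–B bond without hydrolysing the acetate.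

Step 7
Reactants: 8 primary alcohol
Product: 9 (2Z,6R)-3-methyl-8-oxo-6-[2-(triethylsilyloxy)propan-2-yl]oct-2-en-1-yl acetate
Conditions: Dess–Martin periodinane, pyridine, CH2Cl2, 0 °C → rt
Reagents that add atoms: none
Why: Dess–Martin oxidation to the C3 aldehyde under buffered conditions; C1 is β to the carbonyl and cannot epimerise.

Step 8
Reactants: 10 (S)-4-benzyloxazolidin-2-one, 11 hex-5-enoyl chloride
Product: 12 (S)-4-benzyl-3-(hex-5-enoyl)oxazolidin-2-one
Conditions: Et3N, DMAP (10 mol%), CH2Cl2, 0 °C → rt
Reagents that add atoms: none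
Why: DMAP-catalysed N-acylation of the oxazolidinone by the acid chloride.

Step 9
Reactants: 12 hexenoyl imide
Product: 13 (S)-4-benzyl-3-[(5E)-7-oxohept-5-enoyl]oxazolidin-2-one
Conditions: crotonaldehyde (5 equiv), second-generation Hoveyda–Grubbs catalyst RuCl2(H2IMes)(=CH-C6H4-2-OiPr) (3 mol%), CH2Cl2, 40 °C
Reagents that add atoms: (E)-crotonaldehyde, C/C=C/C=O
Why: Olefin cross-metathesis of a terminal alkene with an electron-poor enal partner, which should give the (E)-enal with loss of propene.

Step 10
Reactants: 13 enal imide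
Product: 14 (S)-4-benzyl-3-[(5Z)-6-iodo-7-oxohept-5-enoyl]oxazolidin-2-one
Conditions: I2 (1.5 equiv), K2CO3 (1.2 equiv), DMAP (20 mol%), THF/H2O 1:1, rt
Reagents that add atoms: iodine, II
Why: Amine-catalysed α-iodination of the enal (conjugate addition of DMAP, iodination of the enolate, E1cB loss of DMAP, a Morita–Baylis–Hillman-type sequence), which keeps CHO trans to C6 and so places iodine cis to C6; the imide should tolerate carbonate for the short reaction time.

Step 11
Reactants: 14 α-iodoenal
Product: 15 (S)-4-benzyl-3-[(5Z)-7-hydroxy-6-iodohept-5-enoyl]oxazolidin-2-one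
Conditions: NaBH4, CeCl3·7H2O, MeOH/THF, −78 → −40 °C
Reagents that add atoms: none
Why: Luche 1,2-reduction of the aldehyde, which is far faster than hydride attack on the imide at this temperature.

Step 12
Reactants: 15 iodoallylic alcohol
Product: 16 (S)-4-benzyl-3-[(5Z)-7-(tert-butyldiphenylsilyloxy)-6-iodohept-5-enoyl]oxazolidin-2-one
Conditions: TBDPSCl, imidazole, CH2Cl2, 0 °C → rt
Reagents that add atoms: tert-butyldiphenylsilyl chloride, CC(C)(C)[Si](Cl)(c1ccccc1)c1ccccc1
Why: Silylation of the primary allylic alcohol C19–OH with a group that withstands the acid of step 14.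

Step 13
Reactants: 16 iodoalkenyl imide, 9 aldehyde
Product: 18 syn-aldol adduct (C3–OH; C1 R and C3 R and C4 S by CIP in the imide), via Z-boron enolate 17 (not isolated)
Conditions: 16, Bu2BOTf, Et3N, CH2Cl2, −78 → 0 °C; 9, −78 → 0 °C; pH 7 buffer, MeOH, 30% H2O2, 0 °C
Reagents that add atoms: dibutylboron triflate (boron held only in 17), CCCCB(CCCC)OS(=O)(=O)C(F)(F)F
Why: Evans syn-aldol, in which the (Z)-boron enolate reacts through a closed Zimmerman–Traxler chair with the imide dipoles opposed and the benzyl group of the (S)-auxiliary blocks one enolate face, so that C3 and C4 are set syn in the absolute sense of the target, while the remote C1 centre of the aldehyde has little influence.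

Step 14
Reactants: 18 aldol adduct
Product: 20 tetrahydrofuran imide (2,2-dimethyl THF ring O–C15–C1–C2–C3 with C4 and C14 cis), via C3/C15 diol 19 (not isolated)
Conditions: TsOH·H2O (0.2 equiv), CH2Cl2, 0 °C → rt
Reagents that add atoms: none
Why: Acid-catalysed cyclodehydration of a 1,4-diol with one tertiary carbinol, in which the acid removes the TES group and ionises the tertiary C15–O bond and the C3 hydroxyl captures the cation in a five-membered closure, so that the C3–O bond is never broken and C3 keeps the configuration set in step 13.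

Step 15
Reactants: 20 tetrahydrofuran imide
Product: 21 diol (C18–OH and C10–OH; C1 R, C3 R, C4 R)
Conditions: LiBH4 (4 equiv), MeOH (4 equiv), THF, 0 °C → rt
Reagents that add atoms: none
Why: Reductive cleavage of the N-acyl oxazolidinone by LiBH4 gives the C18 primary alcohol and returns the auxiliary, and the same hydride removes the C10 acetate, while the alkenyl iodide and the silyl ether are untouched.

Step 16
Reactants: 21 diol
Product: 22 hydroxy (Z)-enal (C10 aldehyde, C18–OH)
Conditions: MnO2 (activated, 20 equiv), CH2Cl2, rt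
Reagents that add atoms: none
Why: MnO2 oxidises only the allylic C10 alcohol and leaves the saturated C18 alcohol, and its neutral heterogeneous conditions should keep the Z geometry of the neral-type enal.

Step 17
Reactants: 22 hydroxy enal
Product: 23 hydroxy (Z)-1,3-diene (C9=C10 terminal alkene, C18–OH)
Conditions: Ph3PCH3Br (3 equiv), KN(SiMe3)2 (2.8 equiv), THF, 0 °C; then 22, −78 → 0 °C
Reagents that add atoms: methyltriphenylphosphonium bromide, C[P+](c1ccccc1)(c1ccccc1)c1ccccc1.[Br-]
Why: Wittig methylenation at low temperature converts the enal into the terminal diene without isomerising C11=C12, and the excess ylide covers the free hydroxyl.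

Step 18
Reactants: 23 hydroxy diene
Product: 24 seco iodo-diene (C8 (Z)-iodoalkene, C9=C10 terminal alkene, C18 PMB ether, C19 TBDPS ether)
Conditions: NaH (1.5 equiv), PMBCl (1.3 equiv), Bu4NI (10 mol%), THF/DMF, 0 °C → rt
Reagents that add atoms: 4-methoxybenzyl chloride, COc1ccc(CCl)cc1
Why: Williamson etherification of the primary alkoxide with PMBCl, which the alkenyl iodide, the diene and the silyl ether should tolerate at or below room temperature.

Step 19
Reactants: 24 seco iodo-diene
Product: 26 protected bicyclic diol (14-membered ring closed at C8–C9; C19 TBDPS ether and C18 PMB ether), via C9 B-alkyl-9-BBN 25 (not isolated)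
Conditions: 9-BBN (1.5 equiv), THF, rt; then syringe-pump addition to PdCl2(dppf) (20 mol%), AsPh3 (40 mol%), Cs2CO3 (3 equiv), DMF/THF/H2O, 50 °C, final concentration about 1 mM
Reagents that add atoms: 9-BBN (boron held only in 25), [H]B1C2CCCC1CCC2
Why: B-alkyl Suzuki–Miyaura macrocyclisation: 9-BBN adds anti-Markovnikov to the terminal C9=C10 bond of the diene with boron on C9, zerovalent palladium inserts into the C8–I bond with retention, base converts the borane into a borate that transfers C9 to palladium, and reductive elimination forms the sp3–sp2 bond C8–C9. The closest known reaction type is the intramolecular coupling of an alkyl-9-BBN with an alkenyl iodide used to close medium and large carbocycles. The 14-membered ring closes end to end at the reductive elimination from a palladacycle that holds C8 and C9; no stereocentre is formed, and both trisubstituted alkenes keep the geometry fixed beforehand in neryl acetate and in the (Z)-iodoalkene. The step needs site-selective hydroboration (the bulk of 9-BBN spares the trisubstituted alkenes and the alkenyl iodide is inert to it), retention at C8 (inherent in oxidative addition and reductive elimination), and ring closure over oligomerisation (slow addition at high dilution). The wide bite angle of dppf and the AsPh3 additive should favour reductive elimination over β-hydride elimination, and the cis-disubstituted THF ring with two ring alkenes whose in-ring substituents are cis should bring the chain ends together.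

Step 20
Reactants: 26 protected bicyclic diol
Product: 27 C18 alcohol (C19 TBDPS ether retained)
Conditions: DDQ (1.3 equiv), CH2Cl2/pH 7 buffer 10:1, 0 °C → rt
Reagents that add atoms: none
Why: Oxidative cleavage of the PMB ether by DDQ (hydride abstraction at the electron-rich benzylic position, then hydrolysis) frees C18–OH and leaves the silyl ether and the ring alkenes.

Step 21
Reactants: 27 C18 alcohol
Product: 28 C18 hydrogen malonate (C19 TBDPS ether retained)
Conditions: Meldrum's acid (1.5 equiv), toluene, 95 °C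
Reagents that add atoms: Meldrum's acid, CC1(C)OC(=O)CC(=O)O1
Why: Thermal acylation by Meldrum's acid, in which the alcohol opens the dioxanedione and acetone is lost to give the malonic half-ester directly; it is placed before the enal exists so that no Knoevenagel condensation can compete.

Step 22
Reactants: 28 silyl ether half-ester
Product: 29 C19 allylic alcohol half-ester
Conditions: HF·pyridine, pyridine, THF, 0 °C → rt
Reagents that add atoms: none
Why: Fluoride-mediated cleavage of the primary silyl ether under buffered conditions that leave the half-ester and the THF ring alone.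

Step 23
Reactants: 29 allylic alcohol
Product: 30 CNP0170412.1
Conditions: TEMPO (20 mol%), PhI(OAc)2 (1.2 equiv), CH2Cl2, rt
Reagents that add atoms: none
Why: TEMPO-catalysed oxidation with PhI(OAc)2 (oxoammonium mechanism) takes the primary allylic alcohol to the enal without over-oxidation and tolerates the free acid; the C7=C8 geometry fixed in step 10 is unchanged.

**Compound list**

1 | neryl acetate, (2Z)-3,7-dimethylocta-2,6-dien-1-yl acetate | CC(C)=CCC/C(C)=C\COC(C)=O | starting material
2 | (2Z)-5-[(2R)-3,3-dimethyloxiran-2-yl]-3-methylpent-2-en-1-yl acetate | CC1(C)O[C@@H]1CC/C(C)=C\COC(C)=O | intermediate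
3 | (2Z)-5-[(2R)-3,3-dimethyloxiran-2-yl]-3-methylpent-2-en-1-ol | CC1(C)O[C@@H]1CC/C(C)=C\CO | intermediate
4 | (2Z,6R)-6-(2-hydroxypropan-2-yl)-3-methylocta-2,7-dien-1-ol | C=C[C@@H](CC/C(C)=C\CO)C(C)(C)O | intermediate
5 | (2Z,6R)-6-(2-hydroxypropan-2-yl)-3-methylocta-2,7-dien-1-yl acetate | C=C[C@@H](CC/C(C)=C\COC(C)=O)C(C)(C)O | intermediate
6 | (2Z,6R)-3-methyl-6-[2-(triethylsilyloxy)propan-2-yl]octa-2,7-dien-1-yl acetate | C=C[C@@H](CC/C(C)=C\COC(C)=O)C(C)(C)O[Si](CC)(CC)CC | intermediate
7 | B-alkyl-9-BBN from 6 (boron on the former terminal vinyl carbon, C3) | B1(CC[C@@H](CC/C(C)=C\COC(C)=O)C(C)(C)O[Si](CC)(CC)CC)C2CCCC1CCC2 | intermediate (not isolated)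
8 | (2Z,6R)-8-hydroxy-3-methyl-6-[2-(triethylsilyloxy)propan-2-yl]oct-2-en-1-yl acetate | OCC[C@@H](CC/C(C)=C\COC(C)=O)C(C)(C)O[Si](CC)(CC)CC | intermediate
9 | (2Z,6R)-3-methyl-8-oxo-6-[2-(triethylsilyloxy)propan-2-yl]oct-2-en-1-yl acetate | O=CC[C@@H](CC/C(C)=C\COC(C)=O)C(C)(C)O[Si](CC)(CC)CC | intermediate
10 | (S)-4-benzyloxazolidin-2-one | O=C1OC[C@H](Cc2ccccc2)N1 | starting material
11 | hex-5-enoyl chloride | C=CCCCC(Cl)=O | starting material
12 | (S)-4-benzyl-3-(hex-5-enoyl)oxazolidin-2-one | C=CCCCC(=O)N1[C@@H](Cc2ccccc2)COC1=O | intermediate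
13 | (S)-4-benzyl-3-[(5E)-7-oxohept-5-enoyl]oxazolidin-2-one | O=C/C=C/CCCC(=O)N1[C@@H](Cc2ccccc2)COC1=O | intermediate
14 | (S)-4-benzyl-3-[(5Z)-6-iodo-7-oxohept-5-enoyl]oxazolidin-2-one | O=C/C(I)=C/CCCC(=O)N1[C@@H](Cc2ccccc2)COC1=O | intermediate
15 | (S)-4-benzyl-3-[(5Z)-7-hydroxy-6-iodohept-5-enoyl]oxazolidin-2-one | OC/C(I)=C/CCCC(=O)N1[C@@H](Cc2ccccc2)COC1=O | intermediate
16 | (S)-4-benzyl-3-[(5Z)-7-(tert-butyldiphenylsilyloxy)-6-iodohept-5-enoyl]oxazolidin-2-one | CC(C)(C)[Si](c1ccccc1)(c1ccccc1)OC/C(I)=C/CCCC(=O)N1[C@@H](Cc2ccccc2)COC1=O | intermediate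
17 | (Z)-dibutylboron enolate of 16 | CCCCB(CCCC)O/C(=C\CC/C=C(I)/CO[Si](c1ccccc1)(c1ccccc1)C(C)(C)C)N1[C@@H](Cc2ccccc2)COC1=O | intermediate (not isolated)
18 | syn-aldol adduct: imide with C3–OH, C15–OTES, C10–OAc, C19–OTBDPS, (Z)-C8 iodide | O=C1OC[C@H](Cc2ccccc2)N1C(=O)[C@@H](CC/C=C(I)/CO[Si](c3ccccc3)(c4ccccc4)C(C)(C)C)[C@H](O)C[C@@H](CC/C(C)=C\COC(C)=O)C(C)(C)O[Si](CC)(CC)CC | intermediate
19 | C3/C15 diol from 18 (TES removed) | O=C1OC[C@H](Cc2ccccc2)N1C(=O)[C@@H](CC/C=C(I)/CO[Si](c3ccccc3)(c4ccccc4)C(C)(C)C)[C@H](O)C[C@@H](CC/C(C)=C\COC(C)=O)C(C)(C)O | intermediate (not isolated)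
20 | tetrahydrofuran imide (cis-3,5-disubstituted 2,2-dimethyl THF) | O=C1OC[C@H](Cc2ccccc2)N1C(=O)[C@@H](CC/C=C(I)/CO[Si](c3ccccc3)(c4ccccc4)C(C)(C)C)[C@H]5C[C@@H](CC/C(C)=C\COC(C)=O)C(C)(C)O5 | intermediate
21 | diol with C18–OH and C10–OH | OC[C@@H](CC/C=C(I)/CO[Si](c1ccccc1)(c2ccccc2)C(C)(C)C)[C@H]3C[C@@H](CC/C(C)=C\CO)C(C)(C)O3 | intermediate
22 | hydroxy (Z)-enal (C10 aldehyde) | OC[C@@H](CC/C=C(I)/CO[Si](c1ccccc1)(c2ccccc2)C(C)(C)C)[C@H]3C[C@@H](CC/C(C)=C\C=O)C(C)(C)O3 | intermediate
23 | hydroxy (Z)-1,3-diene | OC[C@@H](CC/C=C(I)/CO[Si](c1ccccc1)(c2ccccc2)C(C)(C)C)[C@H]3C[C@@H](CC/C(C)=C\C=C)C(C)(C)O3 | intermediate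
24 | seco iodo-diene (C18 PMB ether, C19 TBDPS ether) | I/C(CO[Si](c1ccccc1)(c1ccccc1)C(C)(C)C)=C\CC[C@H](COCc1ccc(OC)cc1)[C@H]2C[C@@H](CC/C(C)=C\C=C)C(C)(C)O2 | intermediate
25 | C9 B-alkyl-9-BBN from 24 | I/C(CO[Si](c1ccccc1)(c1ccccc1)C(C)(C)C)=C\CC[C@H](COCc1ccc(OC)cc1)[C@H]2C[C@@H](CC/C(C)=C\CCB3C4CCCC3CCC4)C(C)(C)O2 | intermediate (not isolated)
26 | protected bicyclic diol (C19 TBDPS ether, C18 PMB ether) | C/C1=C/CC/C(CO[Si](c3ccccc3)(c4ccccc4)C(C)(C)C)=C\CC[C@H](COCc5ccc(OC)cc5)[C@H]2C[C@@H](CC1)C(C)(C)O2 | intermediate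
27 | bicyclic C18 alcohol (C19 TBDPS ether) | C/C1=C/CC/C(CO[Si](c3ccccc3)(c4ccccc4)C(C)(C)C)=C\CC[C@H](CO)[C@H]2C[C@@H](CC1)C(C)(C)O2 | intermediate
28 | C18 hydrogen malonate (C19 TBDPS ether) | C/C1=C/CC/C(CO[Si](c3ccccc3)(c4ccccc4)C(C)(C)C)=C\CC[C@H](COC(=O)CC(=O)O)[C@H]2C[C@@H](CC1)C(C)(C)O2 | intermediate
29 | C19 allylic alcohol, C18 hydrogen malonate | C/C1=C/CC/C(CO)=C\CC[C@H](COC(=O)CC(=O)O)[C@H]2C[C@@H](CC1)C(C)(C)O2 | intermediate
30 | CNP0170412.1 | C/C1=C/CC/C(C=O)=C\CC[C@H](COC(=O)CC(=O)O)[C@H]2C[C@@H](CC1)C(C)(C)O2 | target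

**Step count**

Total: 23 steps. Longest linear sequence: 18 steps (steps 1–7 and 13–23, from neryl acetate).

**Steps most likely to fail**

Step 19 (macrocyclisation). Intermolecular coupling may outrun ring closure and give oligomers, the alkylpalladium may undergo β-hydride elimination, or the borane may be lost by protodeboronation before transmetalation. The fallback sets out from 24 and comes back at 26. Hydroboration of 24 as before to 25 is followed by oxidation with NaBO3·4H2O to the primary C9 alcohol F1, and I2, PPh3 and imidazole convert this into the primary C9 iodide F2. Zinc dust with LiCl in THF at 25 °C should insert into the alkyl iodide faster than into the alkenyl iodide and give the C9 alkylzinc iodide F3. Slow addition of this reagent to Pd(PPh3)4, a zerovalent palladium source, in THF/NMP at 50 °C closes the same C8–C9 bond by intramolecular Negishi coupling and gives 26.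

Step 3 (epoxide opening). SN2 attack at the secondary carbon next to the fully substituted C15 may be slow, so that magnesium-halide-promoted rearrangement of the epoxide to a ketone or halohydrin formation takes over. The fallback sets out from 3 and comes back at 4. The epoxide is opened with LiC≡CH·H2NCH2CH2NH2 in DMSO (rt → 45 °C), a small sp carbanion free of Lewis-acidic magnesium halide, which should attack C1 with the same inversion and give (2Z,6R)-6-(2-hydroxypropan-2-yl)-3-methyloct-2-en-7-yn-1-ol F4. Semihydrogenation over Pd/CaCO3 poisoned with Pb(OAc)2 and quinoline (H2, 1 atm) then gives 4.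

Step 14 (cycloetherification). The tertiary C15 cation may lose a proton towards C1 or take a hydride from C1 before the hydroxyl captures it, which would erode the C1 configuration, and the acid may also ionise the allylic acetate. The fallback sets out from 18 and comes back at 20. Dess–Martin oxidation of the C3 carbinol gives the β-keto imide F5, which should be configurationally stable at C4 because allylic strain holds the C4–H bond in the imide plane. Reductive etherification (Et3SiH, BF3·OEt2, CH2Cl2/MeCN, −78 → −30 °C) then closes the ring through the C3–O bond: the silyl ether oxygen adds to the activated ketone and hydride attacks the five-membered oxocarbenium ion on the inside face of the envelope, anti to the C1 side chain. This should leave C4 and C14 cis on the ring and give 20, with C3 now set by the ring rather than by the aldol.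

**Further compounds**

F1 | step 19 | primary C9 alcohol from hydroboration–oxidation of 24 | I/C(CO[Si](c1ccccc1)(c1ccccc1)C(C)(C)C)=C\CC[C@H](COCc1ccc(OC)cc1)[C@H]2C[C@@H](CC/C(C)=C\CCO)C(C)(C)O2
F2 | step 19 | primary C9 iodide | I/C(CO[Si](c1ccccc1)(c1ccccc1)C(C)(C)C)=C\CC[C@H](COCc1ccc(OC)cc1)[C@H]2C[C@@H](CC/C(C)=C\CCI)C(C)(C)O2
F3 | step 19 | C9 alkylzinc iodide | I/C(CO[Si](c1ccccc1)(c1ccccc1)C(C)(C)C)=C\CC[C@H](COCc1ccc(OC)cc1)[C@H]2C[C@@H](CC/C(C)=C\CC[Zn]I)C(C)(C)O2
F4 | step 3 | (2Z,6R)-6-(2-hydroxypropan-2-yl)-3-methyloct-2-en-7-yn-1-ol | C#C[C@@H](CC/C(C)=C\CO)C(C)(C)O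
F5 | step 14 | β-keto imide (C3 ketone of 18) | O=C1OC[C@H](Cc2ccccc2)N1C(=O)[C@@H](CC/C=C(I)/CO[Si](c3ccccc3)(c4ccccc4)C(C)(C)C)C(=O)C[C@@H](CC/C(C)=C\COC(C)=O)C(C)(C)O[Si](CC)(CC)CC
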